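**Retrosynthetic overview**

1. The (2S) target comes from a fully protected flavanone (flavonol phenols as benzyl ethers, flavanone 5-OH as a silyl ether) by two non-basic deprotections that cannot racemise C2.
2. Ring C of the flavanone is the last ring formed: the C2–C3 bond and the C2 stereocentre are made together by an enantioselective dirhodium-carbenoid 1,6 C–H insertion of a ring-A α-diazoketone into its ortho ArO–CH2–Ar ether.
3. Enabling feature: C2 is both benzylic to ring B and α to O1, so in the precursor it is an electron-rich ArO–CH2–Ar methylene with two enantiotopic hydrogens, held six atoms from the carbenoid carbon (future C3) by the ortho O1/C4 pattern of ring A.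
4. The diazoketone comes from the aryl methyl ketone by diazo transfer; the ketone comes from a Mitsunobu union of 2,6-dihydroxy-4-methoxyacetophenone (ring A) with a ring-B benzyl alcohol.
5. The ring-B benzyl alcohol comes from SNAr of 7,4'-di-O-benzylkaempferol (through O3) on 4-fluorobenzaldehyde; the flavonol rings are bought intact as kaempferol. Order: flavonol rings (purchased), ring B attached, ring A attached, ring C closed.

Key step: step 7

Remark on the chemistry: the absolute sense of induction of a chiral dirhodium carboxylate on this diazoketone cannot be predicted with certainty; the route uses whichever enantiomer of Rh2(DOSP)4 delivers the 2S product in a test run.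

**Route**

Step 1
Reactants: 1 kaempferol
Product: 2 7,4'-di-O-benzylkaempferol (7-(benzyloxy)-2-[4-(benzyloxy)phenyl]-3,5-dihydroxy-4H-chromen-4-one)
Conditions: BnBr (2.1 equiv), K2CO3 (2.2 equiv), DMF, 0 °C to rt, Ar
Reagents that add atoms: benzyl bromide, BrCc1ccccc1
Why: Williamson ether synthesis under weak base should take the two most acidic, non-chelated phenols (7-OH and 4'-OH) first, while the 3-OH and 5-OH, both hydrogen-bonded to the C4 carbonyl, stay free at this stoichiometry.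

Step 2
Reactants: 2 7,4'-di-O-benzylkaempferol; 3 4-fluorobenzaldehyde
Product: 5 4-({5,7-bis(benzyloxy)-2-[4-(benzyloxy)phenyl]-4-oxo-4H-chromen-3-yl}oxy)benzaldehyde, via 5-hydroxy diaryl ether aldehyde 4 (not isolated)
Conditions: K2CO3, DMF (degassed), 100 °C, Ar; then BnBr, 60 °C
Reagents that add atoms: benzyl bromide, BrCc1ccccc1
Why: Nucleophilic aromatic substitution (SNAr) in which the flavonol 3-oxide, more acidic and more nucleophilic than the chelated 5-OH, displaces fluoride para to the formyl group through a Meisenheimer intermediate, followed in the same pot by Williamson benzylation of the remaining 5-OH so that no free phenol reaches the carbene step.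

Step 3
Reactants: 5 4-({5,7-bis(benzyloxy)-2-[4-(benzyloxy)phenyl]-4-oxo-4H-chromen-3-yl}oxy)benzaldehyde
Product: 6 5,7-bis(benzyloxy)-2-[4-(benzyloxy)phenyl]-3-[4-(hydroxymethyl)phenoxy]-4H-chromen-4-one
Conditions: NaBH4 (0.6 equiv), THF/MeOH, 0 °C
Reagents that add atoms: none
Why: Chemoselective borohydride reduction, since the aryl aldehyde is reduced at 0 °C much faster than the vinylogous ester carbonyl of the fully substituted chromen-4-one.

Step 4
Reactants: 6 5,7-bis(benzyloxy)-2-[4-(benzyloxy)phenyl]-3-[4-(hydroxymethyl)phenoxy]-4H-chromen-4-one; 7 1-(2,6-dihydroxy-4-methoxyphenyl)ethan-1-one (1.5 equiv)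
Product: 8 1-{2-[(4-{[5,7-bis(benzyloxy)-2-(4-(benzyloxy)phenyl)-4-oxo-4H-chromen-3-yl]oxy}phenyl)methoxy]-6-hydroxy-4-methoxyphenyl}ethan-1-one
Conditions: PPh3, DIAD, THF, 0 °C to rt
Reagents that add atoms: none
Why: Mitsunobu reaction in which the acidic chelated phenol of 7 is alkylated by SN2 attack on the alkoxyphosphonium ion of the primary benzylic alcohol, an excess of the symmetric diol 7 (two equivalent hydroxyls) keeping the reaction at the mono-ether.

Step 5
Reactants: 8 1-{2-[(4-{[5,7-bis(benzyloxy)-2-(4-(benzyloxy)phenyl)-4-oxo-4H-chromen-3-yl]oxy}phenyl)methoxy]-6-hydroxy-4-methoxyphenyl}ethan-1-one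
Product: 9 1-{2-[(4-{[5,7-bis(benzyloxy)-2-(4-(benzyloxy)phenyl)-4-oxo-4H-chromen-3-yl]oxy}phenyl)methoxy]-4-methoxy-6-[(triisopropylsilyl)oxy]phenyl}ethan-1-one
Conditions: iPr3SiCl, imidazole, DMAP (cat), DMF, 40 °C
Reagents that add atoms: chlorotriisopropylsilane, CC(C)[Si](Cl)(C(C)C)C(C)C
Why: O-silylation of the last phenol through the imidazole-activated silyl chloride installs a group that has no activated C–H bond, leaves its oxygen hindered and weakly basic toward the later carbenoid, survives the enolate chemistry of step 6 and can later be removed by buffered fluoride without base.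

Step 6
Reactants: 9 1-{2-[(4-{[5,7-bis(benzyloxy)-2-(4-(benzyloxy)phenyl)-4-oxo-4H-chromen-3-yl]oxy}phenyl)methoxy]-4-methoxy-6-[(triisopropylsilyl)oxy]phenyl}ethan-1-one
Product: 11 2-diazo-1-{2-[(4-{[5,7-bis(benzyloxy)-2-(4-(benzyloxy)phenyl)-4-oxo-4H-chromen-3-yl]oxy}phenyl)methoxy]-4-methoxy-6-[(triisopropylsilyl)oxy]phenyl}ethan-1-one, via trifluoroacetyl diketone 10 (not isolated)
Conditions: LiN(SiMe3)2, THF, −78 °C; CF3CO2CH2CF3; aqueous HCl work-up; then 4-acetamidobenzenesulfonyl azide, Et3N, H2O, MeCN, rt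
Reagents that add atoms: 4-acetamidobenzenesulfonyl azide, CC(=O)Nc1ccc(cc1)S(=O)(=O)N=[N+]=[N-]; 2,2,2-trifluoroethyl trifluoroacetate, O=C(OCC(F)(F)F)C(F)(F)F (its trifluoroacetyl group is kept only in 10)
Why: Detrifluoroacetylative diazo transfer (Regitz-type), in which the kinetic lithium enolate of the methyl ketone is C-trifluoroacetylated to the activated 1,3-diketone 10, which then takes the diazo group from the sulfonyl azide and loses the trifluoroacetyl group as the N-acylsulfonamide, a sequence established for aryl methyl ketones.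

Step 7
Reactants: 11 2-diazo-1-{2-[(4-{[5,7-bis(benzyloxy)-2-(4-(benzyloxy)phenyl)-4-oxo-4H-chromen-3-yl]oxy}phenyl)methoxy]-4-methoxy-6-[(triisopropylsilyl)oxy]phenyl}ethan-1-one
Product: 12 (2S)-2-(4-{[5,7-bis(benzyloxy)-2-(4-(benzyloxy)phenyl)-4-oxo-4H-chromen-3-yl]oxy}phenyl)-7-methoxy-5-[(triisopropylsilyl)oxy]-2,3-dihydro-4H-chromen-4-one
Conditions: Rh2(DOSP)4 (dirhodium tetrakis[N-(4-dodecylbenzenesulfonyl)prolinate], 1–2 mol %, enantiomer chosen for (2S)-12), CH2Cl2, −20 °C to rt, slow addition of 11 to the catalyst at high dilution, Ar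
Reagents that add atoms: none
Why: The divalent rhodium carboxylate takes up the diazo carbon of 11, N2 leaves, and the electrophilic rhodium carbenoid at the future C3 inserts through a concerted, asynchronous three-centre transition state with hydride-transfer character into one C–H bond of the ArO–CH2–Ar methylene (the future C2), where the building positive charge is stabilised by the lone pair of O1 and by the para-aryloxy-substituted ring B. The closest known reaction type is the enantioselective intramolecular C–H insertion of 2-alkoxyaryl α-diazoketones to chroman-4-ones under chiral dirhodium N-arenesulfonylprolinates. Ring C of the flavanone is closed by a 1,6 C–H insertion through a six-membered transition state, that is at the carbon–carbon bond C2–C3 and not at O1. The C2 stereocentre is controlled by the catalyst alone: its chiral carboxylate ligand sphere lets the carbenoid reach only one of the two enantiotopic methylene hydrogens, and the insertion goes with retention at that carbon. The step needs chemoselectivity for C–H insertion over oxonium ylide formation with [1,2] benzyl shift (Stevens rearrangement) to a 2-benzylbenzofuran-3-one and over attack at the second ortho oxygen; this is secured by the weakly basic aryl ether oxygen, the reversibility of ylide formation on rhodium, the doubly activated benzylic α-oxy C–H bond, and the bulky OSi(iPr)3 group on the other flank whose oxygen is weakly Lewis basic and whose C–H bonds are unactivated, while slow addition at high dilution suppresses carbene dimerisation and intermolecular reaction with the benzyl ethers of the flavonol half.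

Step 8
Reactants: 12 (2S)-2-(4-{[5,7-bis(benzyloxy)-2-(4-(benzyloxy)phenyl)-4-oxo-4H-chromen-3-yl]oxy}phenyl)-7-methoxy-5-[(triisopropylsilyl)oxy]-2,3-dihydro-4H-chromen-4-one
Product: 13 (2S)-2-(4-{[5,7-bis(benzyloxy)-2-(4-(benzyloxy)phenyl)-4-oxo-4H-chromen-3-yl]oxy}phenyl)-5-hydroxy-7-methoxy-2,3-dihydro-4H-chromen-4-one
Conditions: Bu4NF, AcOH (1:1), THF, 0 °C
Reagents that add atoms: none
Why: Fluoride desilylation driven by the Si–F bond and buffered with acetic acid, so that no phenoxide or enolate can open ring C by retro-oxa-Michael (E1cB) reaction and racemise C2.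

Step 9
Reactants: 13 (2S)-2-(4-{[5,7-bis(benzyloxy)-2-(4-(benzyloxy)phenyl)-4-oxo-4H-chromen-3-yl]oxy}phenyl)-5-hydroxy-7-methoxy-2,3-dihydro-4H-chromen-4-one
Product: 14 (2S)-2-(4-{[5,7-dihydroxy-2-(4-hydroxyphenyl)-4-oxo-4H-chromen-3-yl]oxy}phenyl)-5-hydroxy-7-methoxy-2,3-dihydro-4H-chromen-4-one (CNP0173006.1)
Conditions: H2 (1 atm), 10% Pd/C, EtOAc/MeOH, rt
Reagents that add atoms: none
Why: Catalytic hydrogenolysis of the three aryl benzyl ethers under neutral conditions should leave the flavanone carbonyl, the cyclic benzylic C2–O1 bond (slower to cleave than the acyclic O-benzyl groups), both diaryl ether bonds and the tetrasubstituted flavonol double bond intact and does not touch C2.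

**Compound list**

1 | kaempferol, 3,5,7-trihydroxy-2-(4-hydroxyphenyl)-4H-chromen-4-one | O=c1c(O)c(-c2ccc(O)cc2)oc2cc(O)cc(O)c12 | starting material
2 | 7,4'-di-O-benzylkaempferol, 7-(benzyloxy)-2-[4-(benzyloxy)phenyl]-3,5-dihydroxy-4H-chromen-4-one | O=c1c(O)c(-c2ccc(OCc3ccccc3)cc2)oc2cc(OCc3ccccc3)cc(O)c12 | intermediate
3 | 4-fluorobenzaldehyde | O=Cc1ccc(F)cc1 | starting material
4 | 4-({7-(benzyloxy)-2-[4-(benzyloxy)phenyl]-5-hydroxy-4-oxo-4H-chromen-3-yl}oxy)benzaldehyde (formed in the flask in step 2) | O=Cc1ccc(Oc2c(-c3ccc(OCc4ccccc4)cc3)oc3cc(OCc4ccccc4)cc(O)c3c2=O)cc1 | intermediate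
5 | 4-({5,7-bis(benzyloxy)-2-[4-(benzyloxy)phenyl]-4-oxo-4H-chromen-3-yl}oxy)benzaldehyde | O=Cc1ccc(Oc2c(-c3ccc(OCc4ccccc4)cc3)oc3cc(OCc4ccccc4)cc(OCc4ccccc4)c3c2=O)cc1 | intermediate
6 | 5,7-bis(benzyloxy)-2-[4-(benzyloxy)phenyl]-3-[4-(hydroxymethyl)phenoxy]-4H-chromen-4-one | OCc1ccc(Oc2c(-c3ccc(OCc4ccccc4)cc3)oc3cc(OCc4ccccc4)cc(OCc4ccccc4)c3c2=O)cc1 | intermediate
7 | 1-(2,6-dihydroxy-4-methoxyphenyl)ethan-1-one (2',6'-dihydroxy-4'-methoxyacetophenone) | COc1cc(O)c(C(C)=O)c(O)c1 | starting material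
8 | 1-{2-[(4-{[5,7-bis(benzyloxy)-2-(4-(benzyloxy)phenyl)-4-oxo-4H-chromen-3-yl]oxy}phenyl)methoxy]-6-hydroxy-4-methoxyphenyl}ethan-1-one | COc1cc(O)c(C(C)=O)c(OCc2ccc(Oc3c(-c4ccc(OCc5ccccc5)cc4)oc4cc(OCc5ccccc5)cc(OCc5ccccc5)c4c3=O)cc2)c1 | intermediate
9 | 1-{2-[(4-{[5,7-bis(benzyloxy)-2-(4-(benzyloxy)phenyl)-4-oxo-4H-chromen-3-yl]oxy}phenyl)methoxy]-4-methoxy-6-[(triisopropylsilyl)oxy]phenyl}ethan-1-one | COc1cc(O[Si](C(C)C)(C(C)C)C(C)C)c(C(C)=O)c(OCc2ccc(Oc3c(-c4ccc(OCc5ccccc5)cc4)oc4cc(OCc5ccccc5)cc(OCc5ccccc5)c4c3=O)cc2)c1 | intermediate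
10 | 4,4,4-trifluoro-1-{2-[(4-{[5,7-bis(benzyloxy)-2-(4-(benzyloxy)phenyl)-4-oxo-4H-chromen-3-yl]oxy}phenyl)methoxy]-4-methoxy-6-[(triisopropylsilyl)oxy]phenyl}butane-1,3-dione (formed in the flask in step 6) | COc1cc(O[Si](C(C)C)(C(C)C)C(C)C)c(C(=O)CC(=O)C(F)(F)F)c(OCc2ccc(Oc3c(-c4ccc(OCc5ccccc5)cc4)oc4cc(OCc5ccccc5)cc(OCc5ccccc5)c4c3=O)cc2)c1 | intermediate
11 | 2-diazo-1-{2-[(4-{[5,7-bis(benzyloxy)-2-(4-(benzyloxy)phenyl)-4-oxo-4H-chromen-3-yl]oxy}phenyl)methoxy]-4-methoxy-6-[(triisopropylsilyl)oxy]phenyl}ethan-1-one | COc1cc(O[Si](C(C)C)(C(C)C)C(C)C)c(C(=O)C=[N+]=[N-])c(OCc2ccc(Oc3c(-c4ccc(OCc5ccccc5)cc4)oc4cc(OCc5ccccc5)cc(OCc5ccccc5)c4c3=O)cc2)c1 | intermediate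
12 | (2S)-2-(4-{[5,7-bis(benzyloxy)-2-(4-(benzyloxy)phenyl)-4-oxo-4H-chromen-3-yl]oxy}phenyl)-7-methoxy-5-[(triisopropylsilyl)oxy]-2,3-dihydro-4H-chromen-4-one | COc1cc(O[Si](C(C)C)(C(C)C)C(C)C)c2c(c1)O[C@H](c1ccc(Oc3c(-c4ccc(OCc5ccccc5)cc4)oc4cc(OCc5ccccc5)cc(OCc5ccccc5)c4c3=O)cc1)CC2=O | intermediate
13 | (2S)-2-(4-{[5,7-bis(benzyloxy)-2-(4-(benzyloxy)phenyl)-4-oxo-4H-chromen-3-yl]oxy}phenyl)-5-hydroxy-7-methoxy-2,3-dihydro-4H-chromen-4-one | COc1cc(O)c2c(c1)O[C@H](c1ccc(Oc3c(-c4ccc(OCc5ccccc5)cc4)oc4cc(OCc5ccccc5)cc(OCc5ccccc5)c4c3=O)cc1)CC2=O | intermediate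
14 | (2S)-2-(4-{[5,7-dihydroxy-2-(4-hydroxyphenyl)-4-oxo-4H-chromen-3-yl]oxy}phenyl)-5-hydroxy-7-methoxy-2,3-dihydro-4H-chromen-4-one (CNP0173006.1) | COc1cc(O)c2c(c1)O[C@H](c1ccc(Oc3c(-c4ccc(O)cc4)oc4cc(O)cc(O)c4c3=O)cc1)CC2=O | target

**Step count and risks**

Total steps: 9. Longest linear sequence: 9 steps (1 to 14), with 3 and 7 entering as purchased building blocks.

Steps most likely to fail:

1. Step 7. The carbenoid may be diverted to the oxonium ylide at the benzyl ether oxygen, followed by [1,2] benzyl shift, or the catalyst may discriminate the two enantiotopic hydrogens too weakly. Enantiomeric purity is to be checked on a chiral stationary phase at 13, where enrichment by crystallisation would also be tried. The fallback closes ring C at O1–C2 instead and sets out from aldehyde 5 and ketone 7. Claisen–Schmidt condensation (KOH, EtOH/THF, rt) should give (E)-1-(2,6-dihydroxy-4-methoxyphenyl)-3-(4-{[5,7-bis(benzyloxy)-2-(4-(benzyloxy)phenyl)-4-oxo-4H-chromen-3-yl]oxy}phenyl)prop-2-en-1-one F1. Intramolecular oxa-Michael addition (NaOAc, EtOH, reflux) should then give racemic 2-(4-{[5,7-bis(benzyloxy)-2-(4-(benzyloxy)phenyl)-4-oxo-4H-chromen-3-yl]oxy}phenyl)-5-hydroxy-7-methoxy-2,3-dihydro-4H-chromen-4-one F2. Its enantiomers are separated by preparative HPLC on an amylose tris(3,5-dimethylphenylcarbamate) stationary phase, and the (2S) enantiomer is compound 13, where the route is rejoined before step 9.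

2. Step 2. Substitution by the chelated, delocalised 3-oxide may be sluggish at a temperature where the flavonolate degrades oxidatively under base, or arylation may stray to O5. The fallback sets out from 2 and uses metal-free O-arylation by ligand coupling at iodine. (4-Formylphenyl)(2,4,6-trimethoxyphenyl)iodonium 4-methylbenzenesulfonate F3 would be made from 4-iodobenzaldehyde (mCPBA, TsOH, MeCN, then 1,3,5-trimethoxybenzene). With K2CO3 in MeCN at rt to 40 °C it should transfer its electron-poor aryl group to O3 and give 4. Compound 4 is then isolated and benzylated (BnBr, K2CO3, DMF, 60 °C) to 5, where the route is rejoined.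

3. Step 6. The triisopropylsilyl group may migrate from the phenol oxygen to the enolate oxygen, or C-acylation of the hindered enolate may stay incomplete. The fallback avoids the enolate and sets out from 9. Riley oxidation (SeO2, dioxane/H2O, 90 °C) should give the arylglyoxal 2-{2-[(4-{[5,7-bis(benzyloxy)-2-(4-(benzyloxy)phenyl)-4-oxo-4H-chromen-3-yl]oxy}phenyl)methoxy]-4-methoxy-6-[(triisopropylsilyl)oxy]phenyl}-2-oxoacetaldehyde F4. Condensation with TsNHNH2 at the aldehyde carbon (THF, 0 °C) should give the α-keto tosylhydrazone F5. Et3N in CH2Cl2 at rt (Bamford–Stevens-type loss of sulfinate) should then give diazoketone 11, where the route is rejoined.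

**Further compounds**

F1 | step 7 | (E)-1-(2,6-dihydroxy-4-methoxyphenyl)-3-(4-{[5,7-bis(benzyloxy)-2-(4-(benzyloxy)phenyl)-4-oxo-4H-chromen-3-yl]oxy}phenyl)prop-2-en-1-one | COc1cc(O)c(C(=O)/C=C/c2ccc(Oc3c(-c4ccc(OCc5ccccc5)cc4)oc4cc(OCc5ccccc5)cc(OCc5ccccc5)c4c3=O)cc2)c(O)c1
F2 | step 7 | racemic 2-(4-{[5,7-bis(benzyloxy)-2-(4-(benzyloxy)phenyl)-4-oxo-4H-chromen-3-yl]oxy}phenyl)-5-hydroxy-7-methoxy-2,3-dihydro-4H-chromen-4-one | COc1cc(O)c2c(c1)OC(c1ccc(Oc3c(-c4ccc(OCc5ccccc5)cc4)oc4cc(OCc5ccccc5)cc(OCc5ccccc5)c4c3=O)cc1)CC2=O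
F3 | step 2 | (4-formylphenyl)(2,4,6-trimethoxyphenyl)iodonium 4-methylbenzenesulfonate | COc1cc(OC)c([I+]c2ccc(C=O)cc2)c(OC)c1.Cc1ccc(cc1)S(=O)(=O)[O-]
F4 | step 6 | 2-{2-[(4-{[5,7-bis(benzyloxy)-2-(4-(benzyloxy)phenyl)-4-oxo-4H-chromen-3-yl]oxy}phenyl)methoxy]-4-methoxy-6-[(triisopropylsilyl)oxy]phenyl}-2-oxoacetaldehyde | COc1cc(O[Si](C(C)C)(C(C)C)C(C)C)c(C(=O)C=O)c(OCc2ccc(Oc3c(-c4ccc(OCc5ccccc5)cc4)oc4cc(OCc5ccccc5)cc(OCc5ccccc5)c4c3=O)cc2)c1
F5 | step 6 | N'-(2-{2-[(4-{[5,7-bis(benzyloxy)-2-(4-(benzyloxy)phenyl)-4-oxo-4H-chromen-3-yl]oxy}phenyl)methoxy]-4-methoxy-6-[(triisopropylsilyl)oxy]phenyl}-2-oxoethylidene)-4-methylbenzenesulfonohydrazide | COc1cc(O[Si](C(C)C)(C(C)C)C(C)C)c(C(=O)C=NNS(=O)(=O)c2ccc(C)cc2)c(OCc2ccc(Oc3c(-c4ccc(OCc5ccccc5)cc4)oc4cc(OCc5ccccc5)cc(OCc5ccccc5)c4c3=O)cc2)c1
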